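**Plan**
1. Retrosynthesis: the seven phenols are masked as MOM ethers, then the two bonds from C3 and C5 of ring A (the central acylphloroglucinol ring) to the two bridge CH2 carbons are cut.
2. Enabling feature: each bridge joins a ring A carbon lying between two oxygens to the benzylic carbon on C1 of a fully substituted side ring. Written as ring A C–Br plus side-ring CH2–ZnCl, only the hetero-trimer can form.
3. Ring A: phloroglucinol is acylated, brominated at C3 and C5, and MOM-protected.
4. Side ring: 2,4,6-trihydroxytoluene is acetylated, the methoxy group is fixed between the methyl- and acetyl-bearing carbons, the last ring carbon is formylated, and the aldehyde is taken to the benzylzinc chloride.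
5. Forward order: no ring is formed; the three aromatic rings are linked in one twofold Negishi coupling, then all MOM groups are removed.
6. Stereochemistry: the single (R) centre is bought with (R)-2-methylbutanoic acid and is carried only through acidic or neutral, non-enolising steps.

Key step: step 13

Assumption: (R)-2-methylbutanoic acid of high enantiomeric purity is a purchasable starting material, and the benzylzinc reagent 17 is handled as a titrated THF solution.

**Step 1**
Reactants: 1 (R)-2-methylbutanoic acid; 2 phloroglucinol
Product: 4 (R)-2-methyl-1-(2,4,6-trihydroxyphenyl)butan-1-one, via (R)-2-methylbutanoyl chloride 3 (not isolated)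
Conditions: (COCl)2, DMF (cat.), CH2Cl2, 0 °C → rt, evaporate; then 2, AlCl3, PhNO2/CH2Cl2, 0 °C → rt; aq. HCl work-up
Reagents that add atoms: none
Why: Friedel–Crafts C-acylation of the very nucleophilic phloroglucinol stops after one acyl group because the product ring is deactivated, and in the base-free, cold medium the acid chloride has no path through a ketene, so the (R) centre of 1 should be retained.

**Step 2**
Reactants: 4 (R)-2-methyl-1-(2,4,6-trihydroxyphenyl)butan-1-one
Product: 5 (R)-1-(3,5-dibromo-2,4,6-trihydroxyphenyl)-2-methylbutan-1-one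
Conditions: NBS (2.05 equiv), MeCN, −10 → 0 °C, dark
Reagents that add atoms: N-bromosuccinimide, O=C1CCC(=O)N1Br
Why: Electrophilic aromatic bromination should place one bromine on each of the two open ring carbons C3 and C5, both flanked by two hydroxyls, and no strong acid is formed that could touch the α-centre.

**Step 3**
Reactants: 5 (R)-1-(3,5-dibromo-2,4,6-trihydroxyphenyl)-2-methylbutan-1-one
Product: 6 (R)-1-[3,5-dibromo-2,4,6-tris(methoxymethoxy)phenyl]-2-methylbutan-1-one
Conditions: MOMCl (6 equiv), iPr2NEt (8 equiv), nBu4NI (cat.), CH2Cl2, 0 → 40 °C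
Reagents that add atoms: chloromethyl methyl ether, COCCl
Why: In this Williamson-type MOM ether formation the bromine atoms make all three phenols acidic enough for an amine base, including the two hydrogen-bonded ones, and the non-enolising base leaves the α-stereocentre alone.

**Step 4**
Reactants: 7 2,4,6-trihydroxytoluene
Product: 8 1-(2,4,6-trihydroxy-3-methylphenyl)ethan-1-one
Conditions: AcCl (1.0 equiv), AlCl3, PhNO2/CH2Cl2, 0 °C → rt; aq. HCl work-up
Reagents that add atoms: acetyl chloride, CC(Cl)=O
Why: In this Friedel–Crafts acylation the two open ring positions of 7 are equivalent by symmetry, so only one mono-acetyl product can form, and the new ketone deactivates the ring against a second acylation.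

**Step 5**
Reactants: 8 1-(2,4,6-trihydroxy-3-methylphenyl)ethan-1-one
Product: 9 1-[2-hydroxy-4,6-bis(methoxymethoxy)-3-methylphenyl]ethan-1-one
Conditions: MOMCl (2.1 equiv), iPr2NEt (2.5 equiv), CH2Cl2, 0 °C
Reagents that add atoms: chloromethyl methyl ether, COCCl
Why: Selective MOM ether formation should take the para hydroxyl and the less hindered ortho hydroxyl, while the ortho hydroxyl wedged between the methyl and acetyl groups stays locked in its hydrogen bond to the carbonyl and remains free.

**Step 6**
Reactants: 9 1-[2-hydroxy-4,6-bis(methoxymethoxy)-3-methylphenyl]ethan-1-one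
Product: 10 1-[2-methoxy-4,6-bis(methoxymethoxy)-3-methylphenyl]ethan-1-one
Conditions: MeI, K2CO3, DMF, rt → 40 °C
Reagents that add atoms: iodomethane, CI
Why: Williamson methylation of the one remaining, chelated phenol fixes the methoxy group between the methyl- and acetyl-bearing carbons, exactly where the target carries it.

**Step 7**
Reactants: 10 1-[2-methoxy-4,6-bis(methoxymethoxy)-3-methylphenyl]ethan-1-one
Product: 11 1-(4,6-dihydroxy-2-methoxy-3-methylphenyl)ethan-1-one
Conditions: HCl (3 M aq.), MeOH, 50 °C
Reagents that add atoms: none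
Why: Acid-catalysed acetal exchange with methanol cleaves both MOM ethers while the aryl methyl ether is inert, which frees the two phenols needed to activate the last ring carbon for formylation.

**Step 8**
Reactants: 11 1-(4,6-dihydroxy-2-methoxy-3-methylphenyl)ethan-1-one
Product: 12 3-acetyl-2,6-dihydroxy-4-methoxy-5-methylbenzaldehyde
Conditions: Cl2CHOMe, TiCl4, CH2Cl2, −10 °C → rt; then H2O
Reagents that add atoms: dichloromethyl methyl ether, COC(Cl)Cl; water, O
Why: Rieche formylation through the titanium phenoxide delivers the electrophile to the only open ring carbon, which lies between the two hydroxyls, and unlike a Vilsmeier reagent it does not draw the ortho-hydroxyacetophenone unit into chromone formation.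

**Step 9**
Reactants: 12 3-acetyl-2,6-dihydroxy-4-methoxy-5-methylbenzaldehyde
Product: 13 3-acetyl-4-methoxy-2,6-bis(methoxymethoxy)-5-methylbenzaldehyde
Conditions: MOMCl (5 equiv), iPr2NEt (6 equiv), nBu4NI (cat.), CH2Cl2, 0 → 40 °C
Reagents that add atoms: chloromethyl methyl ether, COCCl
Why: MOM ether formation with an amine base cannot enolise the acetyl group, so no aldol condensation with the aldehyde competes, and excess reagent with iodide catalysis should overcome the hydrogen bonds of both phenols to the carbonyl groups.

**Step 10**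
Reactants: 13 3-acetyl-4-methoxy-2,6-bis(methoxymethoxy)-5-methylbenzaldehyde
Product: 14 1-[3-(hydroxymethyl)-6-methoxy-2,4-bis(methoxymethoxy)-5-methylphenyl]ethan-1-one
Conditions: NaBH4 (0.5 equiv), MeOH/THF, −20 °C
Reagents that add atoms: none
Why: Chemoselective borohydride reduction should take the aldehyde far faster than the acetyl ketone, which is twisted out of conjugation and shielded by two ortho substituents.

**Step 11**
Reactants: 14 1-[3-(hydroxymethyl)-6-methoxy-2,4-bis(methoxymethoxy)-5-methylphenyl]ethan-1-one
Product: 16 1-[3-(chloromethyl)-6-methoxy-2,4-bis(methoxymethoxy)-5-methylphenyl]ethan-1-one, via benzylic mesylate 15 (not isolated)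
Conditions: MsCl, Et3N, LiCl, THF, 0 °C → rt
Reagents that add atoms: lithium chloride, [Li+].[Cl-]
Why: Mesylation followed by SN2 displacement with chloride converts the benzylic alcohol to the chloride under acid-free conditions that spare the MOM acetals, and the twisted alkoxy groups together with the electron-withdrawing acetyl group should keep the chloride from ionising.

**Step 12**
Reactants: 16 1-[3-(chloromethyl)-6-methoxy-2,4-bis(methoxymethoxy)-5-methylphenyl]ethan-1-one
Product: 17 [3-acetyl-4-methoxy-2,6-bis(methoxymethoxy)-5-methylbenzyl]zinc chloride (LiCl-complexed solution in THF)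
Conditions: Zn dust (activated with BrCH2CH2Br and Me3SiCl), LiCl, THF, 25 °C; titrate and use directly
Reagents that add atoms: zinc, [Zn]
Why: LiCl-mediated direct insertion of zinc into a benzylic C–Cl bond is a known reaction that tolerates aryl ketones, and LiCl pulls the organozinc off the metal surface, which keeps Wurtz coupling low.

**Step 13**
Reactants: 6 (R)-1-[3,5-dibromo-2,4,6-tris(methoxymethoxy)phenyl]-2-methylbutan-1-one; 17 [3-acetyl-4-methoxy-2,6-bis(methoxymethoxy)-5-methylbenzyl]zinc chloride (about 3 equiv)
Product: 19 hepta-MOM ether (R)-1-{3,5-bis[3-acetyl-4-methoxy-2,6-bis(methoxymethoxy)-5-methylbenzyl]-2,4,6-tris(methoxymethoxy)phenyl}-2-methylbutan-1-one, via mono-benzylated aryl bromide 18 (not isolated)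
Conditions: Pd(OAc)2 (5 mol %), SPhos (10 mol %), THF, 25 → 60 °C
Reagents that add atoms: none
Why: Zerovalent palladium, formed in the flask from Pd(OAc)2 and SPhos, inserts into a C–Br bond of 6, the benzylzinc chloride 17 hands its benzyl group to the resulting divalent arylpalladium bromide, and reductive elimination forges the aryl–CH2 bond; the cycle then repeats at the second bromide through 18. The closest known reaction type is the Negishi coupling of LiCl-solubilised benzylic zinc chlorides with di-ortho-substituted, electron-rich aryl bromides under palladium/biarylphosphine catalysis. No ring is closed and no stereocentre is created; three preformed rings are linked by the bonds C3–CH2 and C5–CH2 of ring A. The step needs chemoselectivity (cross-coupling over benzyl homocoupling, protodebromination and carbonyl addition) and completeness at both hindered sites: the fixed roles of bromide and zinc reagent exclude any other pairing, the benzyl group has no β-hydrogen, the bulky electron-rich ligand speeds oxidative addition between the two OMOM groups, and an excess of the reactive zinc reagent should drive the second coupling. The neutral, base-free medium and the weakly basic C–Zn bond should leave the enolisable (R) centre, the three ketones and the seven acetals untouched.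

**Step 14**
Reactants: 19 hepta-MOM ether of the target
Product: 20 (R)-1-{3,5-bis[(3-acetyl-2,6-dihydroxy-4-methoxy-5-methylphenyl)methyl]-2,4,6-trihydroxyphenyl}-2-methylbutan-1-one (target, CNP0201397.1)
Conditions: HCl (3 M aq.), MeOH/THF, 45 °C, argon
Reagents that add atoms: none
Why: Acid-catalysed transacetalisation with methanol removes all seven MOM groups, every ring carbon of the product is substituted so released formaldehyde equivalents find no nucleophilic site, and the vinylogous-acid character of the 2,4,6-trihydroxyaryl ketone disfavours enolisation toward the α-stereocentre.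

**Compound list**
1 | (R)-2-methylbutanoic acid | CC[C@@H](C)C(=O)O | starting material
2 | phloroglucinol (benzene-1,3,5-triol) | Oc1cc(O)cc(O)c1 | starting material
3 | (R)-2-methylbutanoyl chloride | CC[C@@H](C)C(Cl)=O | intermediate (not isolated)
4 | (R)-2-methyl-1-(2,4,6-trihydroxyphenyl)butan-1-one | CC[C@@H](C)C(=O)c1c(O)cc(O)cc1O | intermediate
5 | (R)-1-(3,5-dibromo-2,4,6-trihydroxyphenyl)-2-methylbutan-1-one | CC[C@@H](C)C(=O)c1c(O)c(Br)c(O)c(Br)c1O | intermediate
6 | (R)-1-[3,5-dibromo-2,4,6-tris(methoxymethoxy)phenyl]-2-methylbutan-1-one | CC[C@@H](C)C(=O)c1c(OCOC)c(Br)c(OCOC)c(Br)c1OCOC | intermediate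
7 | 2,4,6-trihydroxytoluene (2-methylbenzene-1,3,5-triol) | Cc1c(O)cc(O)cc1O | starting material
8 | 1-(2,4,6-trihydroxy-3-methylphenyl)ethan-1-one | CC(=O)c1c(O)cc(O)c(C)c1O | intermediate
9 | 1-[2-hydroxy-4,6-bis(methoxymethoxy)-3-methylphenyl]ethan-1-one | CC(=O)c1c(O)c(C)c(OCOC)cc1OCOC | intermediate
10 | 1-[2-methoxy-4,6-bis(methoxymethoxy)-3-methylphenyl]ethan-1-one | CC(=O)c1c(OC)c(C)c(OCOC)cc1OCOC | intermediate
11 | 1-(4,6-dihydroxy-2-methoxy-3-methylphenyl)ethan-1-one | CC(=O)c1c(OC)c(C)c(O)cc1O | intermediate
12 | 3-acetyl-2,6-dihydroxy-4-methoxy-5-methylbenzaldehyde | CC(=O)c1c(OC)c(C)c(O)c(C=O)c1O | intermediate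
13 | 3-acetyl-4-methoxy-2,6-bis(methoxymethoxy)-5-methylbenzaldehyde | CC(=O)c1c(OC)c(C)c(OCOC)c(C=O)c1OCOC | intermediate
14 | 1-[3-(hydroxymethyl)-6-methoxy-2,4-bis(methoxymethoxy)-5-methylphenyl]ethan-1-one | CC(=O)c1c(OC)c(C)c(OCOC)c(CO)c1OCOC | intermediate
15 | [3-acetyl-4-methoxy-2,6-bis(methoxymethoxy)-5-methylphenyl]methyl methanesulfonate | CC(=O)c1c(OC)c(C)c(OCOC)c(COS(C)(=O)=O)c1OCOC | intermediate (not isolated)
16 | 1-[3-(chloromethyl)-6-methoxy-2,4-bis(methoxymethoxy)-5-methylphenyl]ethan-1-one | CC(=O)c1c(OC)c(C)c(OCOC)c(CCl)c1OCOC | intermediate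
17 | [3-acetyl-4-methoxy-2,6-bis(methoxymethoxy)-5-methylbenzyl]zinc chloride | Cl[Zn]Cc1c(OCOC)c(C)c(OC)c(C(C)=O)c1OCOC | intermediate
18 | (R)-1-{3-[3-acetyl-4-methoxy-2,6-bis(methoxymethoxy)-5-methylbenzyl]-5-bromo-2,4,6-tris(methoxymethoxy)phenyl}-2-methylbutan-1-one | CC[C@@H](C)C(=O)c1c(OCOC)c(Br)c(OCOC)c(Cc2c(OCOC)c(C)c(OC)c(C(C)=O)c2OCOC)c1OCOC | intermediate (not isolated)
19 | (R)-1-{3,5-bis[3-acetyl-4-methoxy-2,6-bis(methoxymethoxy)-5-methylbenzyl]-2,4,6-tris(methoxymethoxy)phenyl}-2-methylbutan-1-one | CC[C@@H](C)C(=O)c1c(OCOC)c(Cc2c(OCOC)c(C)c(OC)c(C(C)=O)c2OCOC)c(OCOC)c(Cc2c(OCOC)c(C)c(OC)c(C(C)=O)c2OCOC)c1OCOC | intermediate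
20 | (R)-1-{3,5-bis[(3-acetyl-2,6-dihydroxy-4-methoxy-5-methylphenyl)methyl]-2,4,6-trihydroxyphenyl}-2-methylbutan-1-one | CC[C@@H](C)C(=O)c1c(O)c(Cc2c(O)c(C)c(OC)c(C(C)=O)c2O)c(O)c(Cc2c(O)c(C)c(OC)c(C(C)=O)c2O)c1O | target

**Step count**
Total: 14 steps. Longest linear sequence: 11 steps (steps 4–14, from 7 to 20); the ring A branch (steps 1–3) joins at step 13.

**Steps most likely to fail**

1. Step 13. The second coupling may stall, because after the first benzylation the remaining bromide sits between two OMOM groups next to a bulky diarylmethane, and protodebromination and benzyl homocoupling may then take over. The fallback reverses the polarity and needs no palladium; it sets out from 4 and 11 and comes back at 20. Compound 11 would be aminomethylated at its only open ring carbon with dimethyl(methylidene)ammonium iodide in CH2Cl2 (Mannich reaction) to give 1-{3-[(dimethylamino)methyl]-2,4-dihydroxy-6-methoxy-5-methylphenyl}ethan-1-one F1. Heating two equivalents of F1 with the unprotected acylphloroglucinol 4 in dioxane at about 100 °C should expel dimethylamine and let C3 and then C5 of 4 add to the benzylic electrophile so formed (ortho-quinone-methide-type reactivity). This passes through the mono-bridged compound (R)-1-{3-[(3-acetyl-2,6-dihydroxy-4-methoxy-5-methylphenyl)methyl]-2,4,6-trihydroxyphenyl}-2-methylbutan-1-one F2, which is not isolated, and arrives at 20 without protecting groups.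

2. Step 12. Zinc insertion may give way to Wurtz-type homocoupling or to ionisation of the electron-rich benzylic chloride on the metal surface. The fallback replaces the zinc reagent by a boron reagent; it sets out from 16 and comes back at 19. Palladium-catalysed Miyaura borylation of 16 (B2pin2, Pd2(dba)3, P(4-MeOC6H4)3, KOAc, toluene, 50 °C) would give 1-{6-methoxy-2,4-bis(methoxymethoxy)-5-methyl-3-[(4,4,5,5-tetramethyl-1,3,2-dioxaborolan-2-yl)methyl]phenyl}ethan-1-one F3. A twofold Suzuki–Miyaura coupling of F3 with 6 (Pd(OAc)2, SPhos, K3PO4, toluene/H2O, 80 °C) should then form the same two bridge bonds through 18 and deliver 19.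

3. Step 1. Configurational purity at the α-carbon may erode through reversible enolisation or ketene formation of the acyl chloride–AlCl3 complex. The fallback forms the aryl ketone from an aryllithium and an amide; it sets out from 1 and 2 and comes back at 6, bypassing 4 and 5. Acid chloride 3, made as in step 1, would be treated with N,O-dimethylhydroxylamine hydrochloride and pyridine in CH2Cl2 at 0 °C to give (R)-N-methoxy-N,2-dimethylbutanamide F4. Phloroglucinol 2 would be converted with NaH and MOMCl in DMF into 1,3,5-tris(methoxymethoxy)benzene F5. Directed ortho-lithiation of F5 with n-BuLi in THF at 0 °C should give [2,4,6-tris(methoxymethoxy)phenyl]lithium F6, which would add to F4 at −78 °C; the chelated tetrahedral adduct releases (R)-2-methyl-1-[2,4,6-tris(methoxymethoxy)phenyl]butan-1-one F7 only on aqueous work-up, so the ketone never meets the base. Dibromination of F7 with NBS (2.1 equiv) in MeCN at 0 °C should give 6.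

**Further compounds**
F1 | step 13 | 1-{3-[(dimethylamino)methyl]-2,4-dihydroxy-6-methoxy-5-methylphenyl}ethan-1-one | CC(=O)c1c(OC)c(C)c(O)c(CN(C)C)c1O
F2 | step 13 | (R)-1-{3-[(3-acetyl-2,6-dihydroxy-4-methoxy-5-methylphenyl)methyl]-2,4,6-trihydroxyphenyl}-2-methylbutan-1-one | CC[C@@H](C)C(=O)c1c(O)cc(O)c(Cc2c(O)c(C)c(OC)c(C(C)=O)c2O)c1O
F3 | step 12 | 1-{6-methoxy-2,4-bis(methoxymethoxy)-5-methyl-3-[(4,4,5,5-tetramethyl-1,3,2-dioxaborolan-2-yl)methyl]phenyl}ethan-1-one | CC(=O)c1c(OC)c(C)c(OCOC)c(CB2OC(C)(C)C(C)(C)O2)c1OCOC
F4 | step 1 | (R)-N-methoxy-N,2-dimethylbutanamide | CC[C@@H](C)C(=O)N(C)OC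
F5 | step 1 | 1,3,5-tris(methoxymethoxy)benzene | COCOc1cc(OCOC)cc(OCOC)c1
F6 | step 1 | [2,4,6-tris(methoxymethoxy)phenyl]lithium | [Li]c1c(OCOC)cc(OCOC)cc1OCOC
F7 | step 1 | (R)-2-methyl-1-[2,4,6-tris(methoxymethoxy)phenyl]butan-1-one | CC[C@@H](C)C(=O)c1c(OCOC)cc(OCOC)cc1OCOC
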